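Late in the two earlier runs the solid substrate holds nearly level: near 33.4% of the charge from 8.00 min on in the green run, and near 18.3% from 15.0 min on in the violet run.

in all of them: solid substrate 0.050 M
- green: partner 0.025 M; run made earlier
- violet: partner 0.038 M; run made earlier
- flask: partner 0.0500 M; time 25 min

| run | time / min | solid substrate / % | target / % |
|---|---|---|---|
| green | 2.50 | 35.3 | 2.2 |
| green | 8.00 | 33.7 | 0.6 |
| green | 12.0 | 32.8 | 0.3 |
| green | 20.0 | 33.7 | 0.8 |
| violet | 5.00 | 19.8 | 1.8 |
| violet | 10.0 | 19.1 | 0.3 |
| violet | 15.0 | 18.5 | 0 |
| violet | 20.0 | 18.1 | 0.3 |

(readings scatter by 0.5 percentage points)

1. amount of solid substrate in percent of the solid substrate charged, at 80 s, 6.0 min and 25 min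

Two numbers seem not to go together. The green run lost 66.6% of its solid with partner at 50.0% of the charge, so more solid went than partner was charged. Yet the violet run, with 26 percentage points more partner, lost a further 15 points, less solid than the added partner.

The two levels define one straight line with an offset, and two points give no test of it. Its slope is the solid price of partner, the fraction of the charge of solid lost per extra fraction of partner, 0.581. Its offset, the loss the line assigns to no partner, is 37.6% of the charge. On this line the offset makes up 56.5% of the green run's loss, and the price stays below one. Carried to the flask's partner fraction of 100%, this reckoning puts the level at 4.36%.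

The forecast gives 12%, 6% and 4.5%, judging that “a little solid probably survives”. Its last value comes from a like straight line through the same two levels, so its nearness to this reckoning is no check.

The flask gives 20.4%, 9.79% and 6.26%.

    partner → side product A (k = 0.0640 s⁻¹)
    partner → decomposition product (k = 3.70 × 10⁻⁶ s⁻¹)
    solid substrate ⇌ dissolved substrate, rate k3*(cs3 - [dissolved substrate]) while solid is left; crystals form when [dissolved substrate] > cs3 (solubility = 17.0 mM, k = 0.120 s⁻¹)
    solid substrate + target → side product B (k = 0.720 M⁻¹ s⁻¹)
    dissolved substrate + partner → target (k = 4.00 M⁻¹ s⁻¹)

At 25 min the flask holds 1.9 points more solid substrate than the line's level. At that time in the flask partner, the limiting reagent, stands at 0% of its charge, and dissolved substrate at 34.0% of the solid charged. Stepping back from the flask to the green run's partner fraction at the price of 0.581 turns 6.26% into a reckoned 35.3%, while the green run read 33.4%.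

All runs come from a simulation from invented constants; noise was put on by code.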